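Everything rests on cutting the imidazole ring at C2. One cyclocondensation with triethyl orthoformate places that carbon between the amine nitrogen and the oxime nitrogen of an α-amino ketoxime, forming N3–C2 and N1–C2 and closing the ring as a 1-hydroxyimidazole. The step exploits the unsubstituted C2–H lying between N1 and N3 of the imidazole ring; the oxime supplies the aromatic oxidation level, so only N–O cleavage remains afterwards. The precursor, 3-amino-4-[4-(benzyloxy)phenyl]-1-(4-methoxyphenyl)butan-2-one oxime, holds C4, C5 and both CH2–aryl arms and is made as a single regioisomer from O-benzyltyrosine and a 4-methoxybenzyl Grignard reagent.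

Key step: step 5

Remark: the target is drawn as the neutral hydrogen sulfate; it should be isolated as the inner salt with the imidazolium ion, and the two ring N–H tautomers are one compound.
Remark: the target has no stereocentre; the tyrosine centre is carried nominally as (S) up to compound 12 and is erased in step 5, so any erosion on the way is without consequence.

Step 1
Reactants: 1 N-(tert-butoxycarbonyl)-O-benzyl-L-tyrosine
Product: 3 tert-butyl N-[(2S)-3-[4-(benzyloxy)phenyl]-1-[methoxy(methyl)amino]-1-oxopropan-2-yl]carbamate, via acyl imidazolide 2 (not isolated)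
Conditions: CDI (1,1'-carbonyldiimidazole, 1.1 equiv), CH2Cl2, 0 °C to rt; then MeNHOMe·HCl (1.2 equiv), rt
Reagents that add atoms: N,O-dimethylhydroxylamine hydrochloride, CNOC.Cl
Why: Weinreb amide formation, in which CDI turns the acid into an acyl imidazolide that is aminolysed by N,O-dimethylhydroxylamine while the liberated imidazole takes up the HCl.

Step 2
Reactants: 3 tert-butyl N-[(2S)-3-[4-(benzyloxy)phenyl]-1-[methoxy(methyl)amino]-1-oxopropan-2-yl]carbamate; 4 4-methoxybenzylmagnesium chloride
Product: 6 tert-butyl N-[(2S)-1-[4-(benzyloxy)phenyl]-4-(4-methoxyphenyl)-3-oxobutan-2-yl]carbamate, via tetrahedral magnesium adduct 5 (not isolated)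
Conditions: 4-MeOC6H4CH2MgCl (2.5 equiv, THF solution), THF, −15 °C to rt; then 1 M HCl, 0 °C
Reagents that add atoms: none
Why: Weinreb ketone synthesis, in which one equivalent of the Grignard reagent deprotonates the carbamate N–H and the next adds once to give a chelated tetrahedral adduct that survives until the cold acidic quench, so the ketone is never exposed to the organometallic.

Step 3
Reactants: 6 tert-butyl N-[(2S)-1-[4-(benzyloxy)phenyl]-4-(4-methoxyphenyl)-3-oxobutan-2-yl]carbamate
Product: 7 tert-butyl N-[(2S)-1-[4-(benzyloxy)phenyl]-3-(hydroxyimino)-4-(4-methoxyphenyl)butan-2-yl]carbamate (E/Z mixture)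
Conditions: NH2OH·HCl (2 equiv), NaOAc (2.5 equiv), EtOH–H2O, 60 °C
Reagents that add atoms: hydroxylamine hydrochloride, NO.Cl
Why: Acetate-buffered oxime condensation of the ketone, under which the Boc carbamate and both aryl ethers are stable and either oxime geometry is acceptable.

Step 4
Reactants: 7 tert-butyl N-[(2S)-1-[4-(benzyloxy)phenyl]-3-(hydroxyimino)-4-(4-methoxyphenyl)butan-2-yl]carbamate
Product: 9 (3S)-3-amino-4-[4-(benzyloxy)phenyl]-1-(4-methoxyphenyl)butan-2-one oxime (E/Z mixture), via amine hydrochloride 8 (not isolated)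
Conditions: 4 M HCl in dioxane, rt; then aq. NaHCO3, EtOAc
Reagents that add atoms: none
Why: Acidolytic Boc cleavage (loss of the tert-butyl cation, then decarboxylation) under anhydrous conditions that do not hydrolyse the oxime, followed by neutralisation to the free α-amino oxime.

Step 5
Reactants: 9 (3S)-3-amino-4-[4-(benzyloxy)phenyl]-1-(4-methoxyphenyl)butan-2-one oxime; 10 triethyl orthoformate
Product: 13 4-[4-(benzyloxy)benzyl]-5-(4-methoxybenzyl)-1H-imidazol-1-ol, via formimidate 11 (not isolated), via 4H-imidazole 1-oxide 12 (not isolated)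
Conditions: HC(OEt)3 (4 equiv), AcOH (10 mol %), toluene, 100 °C, EtOH distilled off
Reagents that add atoms: none
Why: Under acid catalysis the primary amine exchanges with the orthoester to give formimidate 11, whose N-protonated form is attacked at carbon by the oxime nitrogen, and loss of ethanol gives the cyclic nitrone 12. This forms N3–C2 and N1–C2 and closes the five-membered ring (N1, C2, N3, C4, C5) in a closure that counts as 5-exo-trig with respect to the exocyclic C=O+ bond of the protonated imidate. Transfer of the C4–H to the nitrone oxygen then gives the aromatic 1-hydroxyimidazole, so no oxidant is needed; the tyrosine-derived stereocentre is erased here and no new one is made. The reaction type is the established orthoester cyclocondensation of α-amino oximes to 1-hydroxyimidazoles (imidazole N-oxide tautomers). The selectivity needed is closure through oxime nitrogen and not oxygen: O-attack would give a six-membered, non-aromatic 1,2,5-oxadiazine by a reversible imidate exchange, whereas N-attack leads to a five-membered ring that aromatises irreversibly, and the acid equilibrates the oxime isomers so that the one whose nitrogen lone pair faces C3 is drained into the product.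

Step 6
Reactants: 13 4-[4-(benzyloxy)benzyl]-5-(4-methoxybenzyl)-1H-imidazol-1-ol
Product: 14 4-[4-(benzyloxy)benzyl]-5-(4-methoxybenzyl)-1H-imidazole
Conditions: TiCl3 (15% in aq. HCl, 3 equiv), MeOH, rt; basic work-up
Reagents that add atoms: none
Why: Two one-electron transfers from trivalent titanium to the protonated N–OH group cleave the weak N–O bond, a standard deoxygenation of 1-hydroxyimidazoles that leaves the benzyl and methyl aryl ethers untouched.

Step 7
Reactants: 14 4-[4-(benzyloxy)benzyl]-5-(4-methoxybenzyl)-1H-imidazole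
Product: 15 4-{[5-(4-methoxybenzyl)-1H-imidazol-4-yl]methyl}phenol
Conditions: H2 (1 atm), 10% Pd/C, MeOH, AcOH (2 equiv), rt
Reagents that add atoms: none
Why: Catalytic hydrogenolysis of the benzylic C–O bond of the aryl benzyl ether over palladium on carbon, with acetic acid protonating the imidazole so that it does not poison the catalyst and with the anisole and the ring–CH2–ring carbon bonds inert.

Step 8
Reactants: 15 4-{[5-(4-methoxybenzyl)-1H-imidazol-4-yl]methyl}phenol
Product: 16 Melanocin F, 4-{[5-(4-methoxybenzyl)-1H-imidazol-4-yl]methyl}phenyl hydrogen sulfate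
Conditions: SO3·pyridine (3 equiv), pyridine, 40 °C; then H2O, pH 6–7, C18 reversed-phase chromatography
Reagents that add atoms: sulfur trioxide–pyridine complex, O=S(=O)([O-])[n+]1ccccc1
Why: O-Sulfation of the phenol by sulfur trioxide transfer from its pyridine complex, in which an N–SO3 adduct of the imidazole, should it form, is itself a labile SO3 donor that is hydrolysed on aqueous work-up, leaving the aryl sulfate as its inner salt.

Compound list
1 | N-(tert-butoxycarbonyl)-O-benzyl-L-tyrosine | CC(C)(C)OC(=O)N[C@@H](Cc1ccc(OCc2ccccc2)cc1)C(=O)O | starting material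
2 | tert-butyl N-[(2S)-3-[4-(benzyloxy)phenyl]-1-(1H-imidazol-1-yl)-1-oxopropan-2-yl]carbamate (acyl imidazolide) | CC(C)(C)OC(=O)N[C@@H](Cc1ccc(OCc2ccccc2)cc1)C(=O)n1ccnc1 | intermediate (not isolated)
3 | tert-butyl N-[(2S)-3-[4-(benzyloxy)phenyl]-1-[methoxy(methyl)amino]-1-oxopropan-2-yl]carbamate (Weinreb amide) | CC(C)(C)OC(=O)N[C@@H](Cc1ccc(OCc2ccccc2)cc1)C(=O)N(C)OC | intermediate
4 | 4-methoxybenzylmagnesium chloride | COc1ccc(C[Mg]Cl)cc1 | starting material
5 | tetrahedral magnesium adduct: O-chloromagnesium N-methoxy-N-methyl hemiaminal of ketone 6 bearing the N-chloromagnesio carbamate (hemiaminal carbon unassigned) | COc1ccc(CC(O[Mg]Cl)(N(C)OC)[C@H](Cc2ccc(OCc3ccccc3)cc2)N([Mg]Cl)C(=O)OC(C)(C)C)cc1 | intermediate (not isolated)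
6 | tert-butyl N-[(2S)-1-[4-(benzyloxy)phenyl]-4-(4-methoxyphenyl)-3-oxobutan-2-yl]carbamate | CC(C)(C)OC(=O)N[C@@H](Cc1ccc(OCc2ccccc2)cc1)C(=O)Cc1ccc(OC)cc1 | intermediate
7 | tert-butyl N-[(2S)-1-[4-(benzyloxy)phenyl]-3-(hydroxyimino)-4-(4-methoxyphenyl)butan-2-yl]carbamate (E/Z mixture) | CC(C)(C)OC(=O)N[C@@H](Cc1ccc(OCc2ccccc2)cc1)C(=NO)Cc1ccc(OC)cc1 | intermediate
8 | (3S)-3-amino-4-[4-(benzyloxy)phenyl]-1-(4-methoxyphenyl)butan-2-one oxime hydrochloride | COc1ccc(CC(=NO)[C@@H](N)Cc2ccc(OCc3ccccc3)cc2)cc1.Cl | intermediate (not isolated)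
9 | (3S)-3-amino-4-[4-(benzyloxy)phenyl]-1-(4-methoxyphenyl)butan-2-one oxime (E/Z mixture; key-step precursor) | COc1ccc(CC(=NO)[C@@H](N)Cc2ccc(OCc3ccccc3)cc2)cc1 | intermediate
10 | triethyl orthoformate | CCOC(OCC)OCC | starting material
11 | ethyl N-[(2S)-1-[4-(benzyloxy)phenyl]-3-(hydroxyimino)-4-(4-methoxyphenyl)butan-2-yl]formimidate | CCOC=N[C@@H](Cc1ccc(OCc2ccccc2)cc1)C(=NO)Cc1ccc(OC)cc1 | intermediate (not isolated)
12 | (4S)-4-[4-(benzyloxy)benzyl]-5-(4-methoxybenzyl)-4H-imidazole 1-oxide (cyclic nitrone) | [O-][N+]1=C(Cc2ccc(OC)cc2)[C@H](Cc2ccc(OCc3ccccc3)cc2)N=C1 | intermediate (not isolated)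
13 | 4-[4-(benzyloxy)benzyl]-5-(4-methoxybenzyl)-1H-imidazol-1-ol | COc1ccc(Cc2c(Cc3ccc(OCc4ccccc4)cc3)ncn2O)cc1 | intermediate
14 | 4-[4-(benzyloxy)benzyl]-5-(4-methoxybenzyl)-1H-imidazole | COc1ccc(Cc2[nH]cnc2Cc2ccc(OCc3ccccc3)cc2)cc1 | intermediate
15 | 4-{[5-(4-methoxybenzyl)-1H-imidazol-4-yl]methyl}phenol | COc1ccc(Cc2[nH]cnc2Cc2ccc(O)cc2)cc1 | intermediate
16 | Melanocin F, 4-{[5-(4-methoxybenzyl)-1H-imidazol-4-yl]methyl}phenyl hydrogen sulfate | COc1ccc(Cc2[nH]cnc2Cc2ccc(OS(=O)(=O)O)cc2)cc1 | target

Total step count: 8
Longest linear sequence: 8 steps (from compound 1)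

Steps most likely to fail

1. Step 5 (cyclocondensation). The ring may close through the oxime oxygen, two amine molecules may be bridged as an intermolecular amidine, or the cyclic nitrone may fail to tautomerise, so that the aromatic ring is not reached cleanly. Fallback: setting out from ketone 6, the Boc group is removed with HCl in dioxane to give (3S)-3-amino-4-[4-(benzyloxy)phenyl]-1-(4-methoxyphenyl)butan-2-one hydrochloride F1. This salt is heated in formamide at about 160 °C (Bredereck imidazole synthesis: N-formylation, imine formation with ammonia from the formamide, cyclodehydration) and should give the N-unsubstituted imidazole directly. The route is rejoined at compound 14, and steps 3 to 6 are bypassed.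

2. Step 8 (sulfation). The imidazole nitrogen may stay sulfonated, the sulfate may be lost by hydrolysis during isolation, or the very polar inner salt may not separate from pyridinium salts. Fallback: setting out from phenol 15, the imidazole nitrogen, which reacts far faster than the phenol, is tritylated (TrCl, Et3N, CH2Cl2, rt) to give 4-{[5-(4-methoxybenzyl)-1-trityl-1H-imidazol-4-yl]methyl}phenol F2; either N-regioisomer serves. Sulfation with SO3·pyridine in pyridine should then give 4-{[5-(4-methoxybenzyl)-1-trityl-1H-imidazol-4-yl]methyl}phenyl hydrogen sulfate F3, a lipophilic compound that can be purified on silica as its tetrabutylammonium salt. Detritylation in 80% aqueous AcOH at rt brings the material back to the route at target 16.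

3. Step 6 (N–O cleavage). Reduction may stop short, or the basic product may be held back in the titanium hydroxide sludge at work-up. Fallback: setting out from 13, the N–O bond is hydrogenolysed on a metal surface instead of by a dissolved one-electron reductant (H2, Raney nickel (Ni), EtOH, rt), coming back to the route at compound 14. This fallback makes no new compound (F0), and any concurrent loss of the benzyl group would only advance material to 15.

Further compounds
F1 | step 5 | (3S)-3-amino-4-[4-(benzyloxy)phenyl]-1-(4-methoxyphenyl)butan-2-one hydrochloride | Cl.COc1ccc(CC(=O)[C@@H](N)Cc2ccc(OCc3ccccc3)cc2)cc1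
F2 | step 8 | 4-{[5-(4-methoxybenzyl)-1-trityl-1H-imidazol-4-yl]methyl}phenol | COc1ccc(Cc2c(Cc3ccc(O)cc3)ncn2C(c2ccccc2)(c2ccccc2)c2ccccc2)cc1
F3 | step 8 | 4-{[5-(4-methoxybenzyl)-1-trityl-1H-imidazol-4-yl]methyl}phenyl hydrogen sulfate | COc1ccc(Cc2c(Cc3ccc(OS(=O)(=O)O)cc3)ncn2C(c2ccccc2)(c2ccccc2)c2ccccc2)cc1
F0 | step 6 | none | none
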